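**Retrosynthetic overview** (side chain numbered C1'–C15' from the arene)
1. C4'–C5': visible-light nickel/photoredox acyl–allyl coupling of Z-enoic acid 14 (C5'–C15') with aryl allyl carbonate 20 (arene + C1'–C4').
2. C10'–C11': photochemical decarboxylative Giese addition of diacid 10 to butenolide 6, anti to the C12' substituent (sets C11'); the lactone CH2–CO2 unit is then cut down to the C11' methyl and the C12' carbinol is oxidised to the ketone.
3. Butenolide 6 comes from 2,3:5,6-di-O-isopropylidene-D-mannofuranose (mannose C2 becomes C13' and is kept; mannose C3 becomes C12', steers C11' and ends as the ketone); the Z C6'=C7' bond is bought in ethyl (Z)-3-iodobut-2-enoate.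
4. Arene–C1': Pd-catalysed O-allylation of 4-methoxy-2-methylphenol with isoprene monoxide, then photo-Claisen [1,3] shift.
5. Rings: the benzene ring is bought; the only ring made is the temporary butenolide (step 3), opened again in step 8.

Assumption: 1, 7, 8, 15 and 16 are commercial; 1 is the only chiral purchase.

**Step 1**
Reactants: 1 2,3:5,6-di-O-isopropylidene-α-D-mannofuranose
Product: 2 (R)-[(4R)-2,2-dimethyl-1,3-dioxolan-4-yl][(4S,5R)-2,2-dimethyl-5-(2-methylprop-1-en-1-yl)-1,3-dioxolan-4-yl]methanol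
Conditions: i-PrPPh3I (3.0 equiv), n-BuLi (2.9 equiv), THF, 0 °C; then 1, −78 to 25 °C
Reagents that add atoms: isopropyltriphenylphosphonium iodide, CC(C)[P+](c1ccccc1)(c1ccccc1)c1ccccc1.[I-]
Why: Wittig olefination of the open-chain aldehyde form of the lactol with a non-stabilised ylide; the mannose C2 and C3 centres (future C13' and C12') are bought and carried through unchanged.

**Step 2**
Reactants: 2 (R)-[(4R)-2,2-dimethyl-1,3-dioxolan-4-yl][(4S,5R)-2,2-dimethyl-5-(2-methylprop-1-en-1-yl)-1,3-dioxolan-4-yl]methanol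
Product: 4 methyl (2Z)-3-[(4S,5R)-2,2-dimethyl-5-(2-methylprop-1-en-1-yl)-1,3-dioxolan-4-yl]prop-2-enoate, via aldehyde 3 (not isolated)
Conditions: H5IO6 (2.2 equiv), EtOAc, 25 °C; filter; then Ph3P=CHCO2Me (1.3 equiv), MeOH, 0 °C
Reagents that add atoms: methyl (triphenylphosphoranylidene)acetate, COC(=O)C=P(c1ccccc1)(c1ccccc1)c1ccccc1
Why: Periodic acid hydrolyses the terminal acetonide and cleaves the resulting triol (Malaprade glycol cleavage) to the α-alkoxy aldehyde, which undergoes a Z-selective Wittig reaction with the stabilised ylide in methanol; no stereocentre is touched, and the minor E ester is removed after step 3 because it cannot close to the butenolide.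

**Step 3**
Reactants: 4 methyl (2Z)-3-[(4S,5R)-2,2-dimethyl-5-(2-methylprop-1-en-1-yl)-1,3-dioxolan-4-yl]prop-2-enoate
Product: 5 (5S)-5-[(1R)-1-hydroxy-3-methylbut-2-en-1-yl]furan-2(5H)-one
Conditions: AcOH/H2O (4:1), 45 °C
Reagents that add atoms: none
Why: Acid hydrolysis of the acetonide followed by spontaneous γ-lactonisation of the Z γ-hydroxy enoate (butenolide formation); only the C12' hydroxyl can close the five-membered ring, which differentiates it from the C13' hydroxyl.

**Step 4**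
Reactants: 5 (5S)-5-[(1R)-1-hydroxy-3-methylbut-2-en-1-yl]furan-2(5H)-one
Product: 6 (5S)-5-{(1R)-1-[(tert-butyldiphenylsilyl)oxy]-3-methylbut-2-en-1-yl}furan-2(5H)-one
Conditions: TBDPSCl (1.3 equiv), imidazole (2.5 equiv), DMAP (cat.), DMF, 25 °C
Reagents that add atoms: tert-butyl(chloro)diphenylsilane, CC(C)(C)[Si](Cl)(c1ccccc1)c1ccccc1
Why: Silyl ether formation on the free allylic hydroxyl under weakly basic conditions that do not enolise the butenolide; the bulky group also shields one face for step 7 and resists 1,2-silyl migration in step 8.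

**Step 5**
Reactants: 7 ethyl (2Z)-3-iodobut-2-enoate; 8 4-ethoxy-4-oxobutylzinc bromide
Product: 9 diethyl (2Z)-3-methylhept-2-enedioate
Conditions: Pd(PPh3)4 (3 mol%), THF, 25 °C
Reagents that add atoms: none
Why: Negishi coupling of the β-iodo enoate with the alkylzinc reagent proceeds with retention, so the alkyl chain ends up cis to the ester (the Z C6'=C7' geometry of the target).

**Step 6**
Reactants: 9 diethyl (2Z)-3-methylhept-2-enedioate
Product: 10 (2Z)-3-methylhept-2-enedioic acid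
Conditions: LiOH·H2O (4 equiv), THF/MeOH/H2O, 45 °C; then 1 M HCl
Reagents that add atoms: lithium hydroxide, [Li+].[OH-]
Why: Saponification of both esters; the β,β-disubstituted enoate keeps its Z geometry under hydroxide.

**Step 7**
Reactants: 6 (5S)-5-{(1R)-1-[(tert-butyldiphenylsilyl)oxy]-3-methylbut-2-en-1-yl}furan-2(5H)-one; 10 (2Z)-3-methylhept-2-enedioic acid
Product: 11 (2Z)-6-[(2S,3S)-2-{(1R)-1-[(tert-butyldiphenylsilyl)oxy]-3-methylbut-2-en-1-yl}-5-oxooxolan-3-yl]-3-methylhex-2-enoic acid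
Conditions: [Ir(dF(CF3)ppy)2(dtbbpy)]PF6 (2 mol%), K2HPO4 (2 equiv), 10 (2 equiv), DMSO, 450 nm LEDs, 25 °C
Reagents that add atoms: none
Why: Photoredox decarboxylative Giese (radical conjugate) addition: only the saturated carboxylate of 10 loses CO2 after oxidation by the excited iridium photocatalyst, and the primary radical adds to the butenolide β-carbon on the face opposite the bulky C5 substituent, so the bought C12' centre fixes C11' trans to it (S in the lactone, R once the ring CH2CO2 has become CH3).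

**Step 8**
Reactants: 11 (2Z)-6-[(2S,3S)-2-{(1R)-1-[(tert-butyldiphenylsilyl)oxy]-3-methylbut-2-en-1-yl}-5-oxooxolan-3-yl]-3-methylhex-2-enoic acid
Product: 13 (2Z,7R,8S,9R)-9-[(tert-butyldiphenylsilyl)oxy]-8-hydroxy-3,7,11-trimethyldodeca-2,10-dienoic acid, via dicesium salt 12 (not isolated)
Conditions: CsOH·H2O (2.1 equiv), DMSO/H2O (9:1), 25 °C, 1 h; then [Ir(dF(CF3)ppy)2(dtbbpy)]PF6 (2 mol%), 2,4,6-triisopropylbenzenethiol (20 mol%), 450 nm LEDs, 25 °C; then cold 0.5 M HCl
Reagents that add atoms: none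
Why: Lactone saponification followed in the same flask by photoredox hydrodecarboxylation with a thiol hydrogen-atom donor turns the ring CH2–CO2 unit into the C11' methyl group (the conjugated carboxylate does not decarboxylate); no stereocentre is touched and decarboxylating before the ketone exists avoids a 1,2-acyl shift of the radical.

**Step 9**
Reactants: 13 (2Z,7R,8S,9R)-9-[(tert-butyldiphenylsilyl)oxy]-8-hydroxy-3,7,11-trimethyldodeca-2,10-dienoic acid
Product: 14 (2Z,7R,9R)-9-[(tert-butyldiphenylsilyl)oxy]-3,7,11-trimethyl-8-oxododeca-2,10-dienoic acid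
Conditions: Dess–Martin periodinane (1.5 equiv), NaHCO3, CH2Cl2, 0 to 25 °C
Reagents that add atoms: none
Why: Dess–Martin oxidation converts the C12' carbinol (the bought centre that steered C11') into the ketone under buffered, non-epimerising conditions.

**Step 10**
Reactants: 15 4-methoxy-2-methylphenol; 16 2-methyl-2-vinyloxirane (isoprene monoxide)
Product: 17 (2E)-4-(4-methoxy-2-methylphenoxy)-2-methylbut-2-en-1-ol
Conditions: Pd2(dba)3·CHCl3 (1 mol%), PPh3 (4 mol%), 16 (1.5 equiv), THF, 25 to 40 °C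
Reagents that add atoms: none
Why: Tsuji–Trost opening of the vinyl epoxide through a (π-allyl)palladium intermediate with O-attack at the unsubstituted terminus; the linear E ether is the thermodynamic product because the branched tertiary aryl ether re-ionises under zerovalent palladium.

**Step 11**
Reactants: 17 (2E)-4-(4-methoxy-2-methylphenoxy)-2-methylbut-2-en-1-ol
Product: 18 (2E)-4-(2-hydroxy-5-methoxy-3-methylphenyl)-2-methylbut-2-en-1-ol
Conditions: hν (254 nm, low-pressure Hg lamp), degassed MeOH (5 mM), quartz flow coil, 25 °C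
Reagents that add atoms: none
Why: Photo-Claisen rearrangement ([1,3] shift through a caged phenoxyl/allyl radical pair) forms the arene–C1' bond at the only free ortho position (para and the other ortho position are blocked), with recombination at the primary allyl terminus and retention of the E alkene.

**Step 12**
Reactants: 18 (2E)-4-(2-hydroxy-5-methoxy-3-methylphenyl)-2-methylbut-2-en-1-ol
Product: 20 (2E)-4-{2-[(tert-butyldimethylsilyl)oxy]-5-methoxy-3-methylphenyl}-2-methylbut-2-en-1-yl methyl carbonate, via phenol carbonate 19 (not isolated)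
Conditions: ClCO2Me (1.1 equiv), pyridine, CH2Cl2, −40 °C; then imidazole, TBSCl (1.5 equiv), DMAP (cat.), 25 °C
Reagents that add atoms: methyl chloroformate, COC(=O)Cl; tert-butyl(chloro)dimethylsilane, CC(C)(C)[Si](C)(C)Cl
Why: Chemoselective acylation of the unhindered primary allylic alcohol over the hindered 2,6-disubstituted phenol, then silylation of the phenol, which would otherwise cyclise onto the π-allyl intermediate in step 13.

**Step 13**
Reactants: 14 (2Z,7R,9R)-9-[(tert-butyldiphenylsilyl)oxy]-3,7,11-trimethyl-8-oxododeca-2,10-dienoic acid; 20 (2E)-4-{2-[(tert-butyldimethylsilyl)oxy]-5-methoxy-3-methylphenyl}-2-methylbut-2-en-1-yl methyl carbonate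
Product: 22 (2E,6Z,11R,13R)-1-{2-[(tert-butyldimethylsilyl)oxy]-5-methoxy-3-methylphenyl}-13-[(tert-butyldiphenylsilyl)oxy]-3,7,11,15-tetramethylhexadeca-2,6,14-triene-5,12-dione, via mixed anhydride 21 (not isolated)
Conditions: 14, (MeOCO)2O (1.2 equiv), 2,6-lutidine (1.2 equiv), DMA, 25 °C, 30 min; then 20 (1.3 equiv), NiBr2(dme) (10 mol%), 4,4'-di-tert-butyl-2,2'-bipyridine (12 mol%), [Ir(ppy)2(dtbbpy)]PF6 (1 mol%), Hantzsch ester (1.5 equiv), 450 nm LEDs, 25 °C
Reagents that add atoms: none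
Why: Proposed new method: a nickel/photoredox reductive acyl–allyl cross-electrophile coupling in which zerovalent nickel ionises the allylic carbonate to an (η3-allyl)nickel species, photoreduction (iridium photocatalyst with Hantzsch ester) gives a monovalent allylnickel that adds oxidatively into the acyl–O bond of mixed anhydride 21, and the acyl(allyl)nickel reductively eliminates at the unsubstituted CH2 terminus with the syn (E) allyl and the Z-enoyl geometry intact, forming C4'–C5' without base so that the skipped dienone and the C11'/C13' centres are not isomerised; the closest known reaction types are nickel-catalysed reductive ketone syntheses from in situ activated carboxylic acids with alkyl halides, nickel-catalysed reductive allylations with allylic carbonates and nickel/photoredox acyl cross-couplings.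

**Step 14**
Reactants: 22 (2E,6Z,11R,13R)-1-{2-[(tert-butyldimethylsilyl)oxy]-5-methoxy-3-methylphenyl}-13-[(tert-butyldiphenylsilyl)oxy]-3,7,11,15-tetramethylhexadeca-2,6,14-triene-5,12-dione
Product: 23 2-[(2E,6Z,11R,13R)-13-hydroxy-3,7,11,15-tetramethyl-5,12-dioxohexadeca-2,6,14-trien-1-yl]-4-methoxy-6-methylphenol
Conditions: Bu4NF (3 equiv), AcOH (3 equiv), THF, 0 to 25 °C
Reagents that add atoms: none
Why: Fluoride desilylation of the aryl and the α-keto secondary silyl ethers, buffered with acetic acid so that the α-hydroxy ketone, the C11' centre and the skipped dienone are not exposed to base.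

**Compound list**
1 | 2,3:5,6-di-O-isopropylidene-α-D-mannofuranose | O[C@H]1O[C@H]([C@H]2COC(C)(C)O2)[C@@H]2OC(C)(C)O[C@H]12 | starting material
2 | (R)-[(4R)-2,2-dimethyl-1,3-dioxolan-4-yl][(4S,5R)-2,2-dimethyl-5-(2-methylprop-1-en-1-yl)-1,3-dioxolan-4-yl]methanol | CC(C)=C[C@H]1OC(C)(C)O[C@H]1[C@H](O)[C@H]1COC(C)(C)O1 | intermediate
3 | (4R,5R)-2,2-dimethyl-5-(2-methylprop-1-en-1-yl)-1,3-dioxolane-4-carbaldehyde | CC(C)=C[C@H]1OC(C)(C)O[C@H]1C=O | intermediate
4 | methyl (2Z)-3-[(4S,5R)-2,2-dimethyl-5-(2-methylprop-1-en-1-yl)-1,3-dioxolan-4-yl]prop-2-enoate | CC(C)=C[C@H]1OC(C)(C)O[C@H]1/C=C\C(=O)OC | intermediate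
5 | (5S)-5-[(1R)-1-hydroxy-3-methylbut-2-en-1-yl]furan-2(5H)-one | CC(C)=C[C@@H](O)[C@H]1OC(=O)C=C1 | intermediate
6 | (5S)-5-{(1R)-1-[(tert-butyldiphenylsilyl)oxy]-3-methylbut-2-en-1-yl}furan-2(5H)-one | CC(C)=C[C@@H](O[Si](c1ccccc1)(c1ccccc1)C(C)(C)C)[C@H]1OC(=O)C=C1 | intermediate
7 | ethyl (2Z)-3-iodobut-2-enoate | CCOC(=O)/C=C(/C)I | starting material
8 | 4-ethoxy-4-oxobutylzinc bromide | CCOC(=O)CCC[Zn]Br | starting material
9 | diethyl (2Z)-3-methylhept-2-enedioate | CCOC(=O)/C=C(/C)CCCC(=O)OCC | intermediate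
10 | (2Z)-3-methylhept-2-enedioic acid | OC(=O)/C=C(/C)CCCC(O)=O | intermediate
11 | (2Z)-6-[(2S,3S)-2-{(1R)-1-[(tert-butyldiphenylsilyl)oxy]-3-methylbut-2-en-1-yl}-5-oxooxolan-3-yl]-3-methylhex-2-enoic acid | CC(C)=C[C@@H](O[Si](c1ccccc1)(c1ccccc1)C(C)(C)C)[C@H]1OC(=O)C[C@@H]1CCC/C(C)=C\C(O)=O | intermediate
12 | dicesium (2Z,7S,8S,9R)-9-[(tert-butyldiphenylsilyl)oxy]-7-(carboxylatomethyl)-8-hydroxy-3,11-dimethyldodeca-2,10-dienoate | [Cs+].[Cs+].CC(C)=C[C@@H](O[Si](c1ccccc1)(c1ccccc1)C(C)(C)C)[C@@H](O)[C@H](CC([O-])=O)CCC/C(C)=C\C([O-])=O | intermediate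
13 | (2Z,7R,8S,9R)-9-[(tert-butyldiphenylsilyl)oxy]-8-hydroxy-3,7,11-trimethyldodeca-2,10-dienoic acid | CC(C)=C[C@@H](O[Si](c1ccccc1)(c1ccccc1)C(C)(C)C)[C@@H](O)[C@H](C)CCC/C(C)=C\C(O)=O | intermediate
14 | (2Z,7R,9R)-9-[(tert-butyldiphenylsilyl)oxy]-3,7,11-trimethyl-8-oxododeca-2,10-dienoic acid | CC(C)=C[C@@H](O[Si](c1ccccc1)(c1ccccc1)C(C)(C)C)C(=O)[C@H](C)CCC/C(C)=C\C(O)=O | intermediate
15 | 4-methoxy-2-methylphenol | COc1ccc(O)c(C)c1 | starting material
16 | 2-methyl-2-vinyloxirane (isoprene monoxide) | CC1(CO1)C=C | starting material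
17 | (2E)-4-(4-methoxy-2-methylphenoxy)-2-methylbut-2-en-1-ol | COc1ccc(OC/C=C(\C)CO)c(C)c1 | intermediate
18 | (2E)-4-(2-hydroxy-5-methoxy-3-methylphenyl)-2-methylbut-2-en-1-ol | COc1cc(C)c(O)c(C/C=C(\C)CO)c1 | intermediate
19 | (2E)-4-(2-hydroxy-5-methoxy-3-methylphenyl)-2-methylbut-2-en-1-yl methyl carbonate | COc1cc(C)c(O)c(C/C=C(\C)COC(=O)OC)c1 | intermediate
20 | (2E)-4-{2-[(tert-butyldimethylsilyl)oxy]-5-methoxy-3-methylphenyl}-2-methylbut-2-en-1-yl methyl carbonate | COc1cc(C)c(O[Si](C)(C)C(C)(C)C)c(C/C=C(\C)COC(=O)OC)c1 | intermediate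
21 | (2Z,7R,9R)-9-[(tert-butyldiphenylsilyl)oxy]-3,7,11-trimethyl-8-oxododeca-2,10-dienoic methyl carbonic anhydride | COC(=O)OC(=O)/C=C(/C)CCC[C@@H](C)C(=O)[C@H](O[Si](c1ccccc1)(c1ccccc1)C(C)(C)C)C=C(C)C | intermediate
22 | (2E,6Z,11R,13R)-1-{2-[(tert-butyldimethylsilyl)oxy]-5-methoxy-3-methylphenyl}-13-[(tert-butyldiphenylsilyl)oxy]-3,7,11,15-tetramethylhexadeca-2,6,14-triene-5,12-dione | COc1cc(C)c(O[Si](C)(C)C(C)(C)C)c(C/C=C(\C)CC(=O)/C=C(/C)CCC[C@@H](C)C(=O)[C@H](O[Si](c2ccccc2)(c2ccccc2)C(C)(C)C)C=C(C)C)c1 | intermediate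
23 | 2-[(2E,6Z,11R,13R)-13-hydroxy-3,7,11,15-tetramethyl-5,12-dioxohexadeca-2,6,14-trien-1-yl]-4-methoxy-6-methylphenol | COc1cc(C)c(O)c(C/C=C(\C)CC(=O)/C=C(/C)CCC[C@@H](C)C(=O)[C@H](O)C=C(C)C)c1 | target

**Total step count:** 14.
**Longest linear sequence:** 9 steps (1, 2, 3, 4, 7, 8, 9, 13, 14).

**Three steps most likely to fail**

Step 13 (the proposed new coupling). Likely failure modes are allyl homodimer, the branched ketone, or isomerisation of the skipped dienone into conjugation. The fallback makes the C4'–C5' bond by classical sulfone carbanion acylation and reductive desulfonylation; it sets out from 13 and 20 and comes back at 22. Acid 13 is esterified with Me3SiCHN2 to methyl (2Z,7R,8S,9R)-9-[(tert-butyldiphenylsilyl)oxy]-8-hydroxy-3,7,11-trimethyldodeca-2,10-dienoate F1. Carbonate 20 is converted with PhSO2Na and Pd(PPh3)4 into the linear allylic sulfone tert-butyl{4-methoxy-2-methyl-6-[(2E)-3-methyl-4-(phenylsulfonyl)but-2-en-1-yl]phenoxy}dimethylsilane F2. The α-lithio derivative of F2 (n-BuLi, THF, −78 °C, 2.2 equiv) acylates F1 (hydroxyl first deprotonated with LiN(SiMe3)2) at its ester carbon, −78 to −30 °C, to give the β-keto sulfone F3. SmI2 in THF/MeOH at −78 °C removes the sulfonyl group to give the skipped dienone alcohol F4, and Dess–Martin oxidation of its C12' carbinol gives 22.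

Step 7 (Giese addition). A primary, unactivated carboxylate is a slow substrate for photoredox decarboxylation, and the butenolide can epimerise at C12' under base. The fallback uses two-electron conjugate addition and cross-coupling; it sets out from 6 and 7 and comes back at 13. Allylcopper (allylMgBr, CuBr·SMe2, Me3SiCl, THF, −78 °C) adds to 6 anti to the C5 substituent to give (4S,5S)-4-allyl-5-{(1R)-1-[(tert-butyldiphenylsilyl)oxy]-3-methylbut-2-en-1-yl}oxolan-2-one F5. Hydroboration of the terminal alkene with 9-BBN and Suzuki–Miyaura coupling with 7 (PdCl2(dppf), K3PO4, DMF/H2O) gives the lactone ethyl ester F6 with the Z geometry retained. F6 is then taken through the conditions of step 8 with 3.2 equiv CsOH (lactone opening and ester hydrolysis before irradiation) to reach 13.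

Step 8 (one-pot saponification and photodecarboxylation). Risks are 1,2-silyl migration in the ring-opened alkoxide, poor selectivity between the two carboxylates, and intramolecular hydrogen abstraction by the primary radical. The fallback removes the carbon by decarbonylation instead of decarboxylation; it sets out from 11 and comes back at 13. i-Bu2AlH (3 equiv, CH2Cl2, −78 °C) reduces the lactone to the lactol F7 while the carboxylic acid is held as its aluminium carboxylate. Stoichiometric RhCl(PPh3)3 (toluene, 110 °C, Tsuji–Wilkinson decarbonylation of the open hydroxy-aldehyde form) then removes the formyl carbon and leaves the C11' methyl group and the free C12' hydroxyl, which is 13.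

**Further compounds**
F1 | step 13 | methyl (2Z,7R,8S,9R)-9-[(tert-butyldiphenylsilyl)oxy]-8-hydroxy-3,7,11-trimethyldodeca-2,10-dienoate | CC(C)=C[C@@H](O[Si](c1ccccc1)(c1ccccc1)C(C)(C)C)[C@@H](O)[C@H](C)CCC/C(C)=C\C(=O)OC
F2 | step 13 | tert-butyl{4-methoxy-2-methyl-6-[(2E)-3-methyl-4-(phenylsulfonyl)but-2-en-1-yl]phenoxy}dimethylsilane | COc1cc(C)c(O[Si](C)(C)C(C)(C)C)c(C/C=C(\C)CS(=O)(=O)c2ccccc2)c1
F3 | step 13 | (2E,6Z,11R,12S,13R)-1-{2-[(tert-butyldimethylsilyl)oxy]-5-methoxy-3-methylphenyl}-13-[(tert-butyldiphenylsilyl)oxy]-12-hydroxy-3,7,11,15-tetramethyl-4-(phenylsulfonyl)hexadeca-2,6,14-trien-5-one (both C4 epimers) | COc1cc(C)c(O[Si](C)(C)C(C)(C)C)c(C/C=C(\C)C(S(=O)(=O)c2ccccc2)C(=O)/C=C(/C)CCC[C@@H](C)[C@H](O)[C@H](O[Si](c2ccccc2)(c2ccccc2)C(C)(C)C)C=C(C)C)c1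
F4 | step 13 | (2E,6Z,11R,12S,13R)-1-{2-[(tert-butyldimethylsilyl)oxy]-5-methoxy-3-methylphenyl}-13-[(tert-butyldiphenylsilyl)oxy]-12-hydroxy-3,7,11,15-tetramethylhexadeca-2,6,14-trien-5-one | COc1cc(C)c(O[Si](C)(C)C(C)(C)C)c(C/C=C(\C)CC(=O)/C=C(/C)CCC[C@@H](C)[C@H](O)[C@H](O[Si](c2ccccc2)(c2ccccc2)C(C)(C)C)C=C(C)C)c1
F5 | step 7 | (4S,5S)-4-allyl-5-{(1R)-1-[(tert-butyldiphenylsilyl)oxy]-3-methylbut-2-en-1-yl}oxolan-2-one | CC(C)=C[C@@H](O[Si](c1ccccc1)(c1ccccc1)C(C)(C)C)[C@H]1OC(=O)C[C@@H]1CC=C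
F6 | step 7 | ethyl (2Z)-6-[(2S,3S)-2-{(1R)-1-[(tert-butyldiphenylsilyl)oxy]-3-methylbut-2-en-1-yl}-5-oxooxolan-3-yl]-3-methylhex-2-enoate | CC(C)=C[C@@H](O[Si](c1ccccc1)(c1ccccc1)C(C)(C)C)[C@H]1OC(=O)C[C@@H]1CCC/C(C)=C\C(=O)OCC
F7 | step 8 | (2Z)-6-[(2S,3S)-2-{(1R)-1-[(tert-butyldiphenylsilyl)oxy]-3-methylbut-2-en-1-yl}-5-hydroxyoxolan-3-yl]-3-methylhex-2-enoic acid (anomer mixture) | CC(C)=C[C@@H](O[Si](c1ccccc1)(c1ccccc1)C(C)(C)C)[C@H]1OC(O)C[C@@H]1CCC/C(C)=C\C(O)=O
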